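**Retrosynthetic overview**

- Target 18 comes from lactone 17 by loss of the two benzyl groups, and 17 from phenol acid 16 by closure of the O1–C2 lactone bond.
- The strategy rests on the benzo ring C4a–C5–C6–C7–C8–C8a, which carries oxygen at C7 and C8a, carbon arms at C4a and C6, and hydrogen at C5 and C8. It is the aldol fold of a chain with an aldehyde at C5 and ketones at C7 and C8a. The chain is stored as the 2,5-disubstituted 4-pyranone 13, and C4a–C5 is formed when it is opened.
- Pyranone 13 is cut at C8–C8a into half-ester 5 (C2 to C4a, C8a and the C4 stereocentre) and enaminone 10 (C5 to C8 with the C6 arm). The formyl carbon C5 is already in place in 10, so no late formylation has to choose between two diketone ends or compete with the ester α-methylene.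
- Half-ester 5 comes from a rhodium/(R)-BINAP conjugate arylation of 5,6-dihydro-2H-pyran-2-one, which sets C4, followed by ring opening and oxidation. Enaminone 10 comes from C-acetylation of the enamine of 4-(3,4-dimethoxyphenyl)butanal.
- Ring order: 4-pyranone (step 7), benzene ring (step 8), lactone ring (step 9).

Key step: step 8

Remark: the atom numbers C2 to C8a of the chroman-2-one of the target are also used for the corresponding atoms of earlier compounds, and boronic acid 1 is taken as a catalogue compound.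

**Route**

Step 1
Reactants: 1 3,4-bis(benzyloxy)phenylboronic acid; 2 5,6-dihydro-2H-pyran-2-one
Product: 3 (4R)-4-[3,4-bis(benzyloxy)phenyl]oxan-2-one
Conditions: Rh(acac)(C2H4)2 (3 mol %), (R)-BINAP (3.3 mol %), 1 (2.5 equiv), dioxane/H2O 10:1, 100 °C
Reagents that add atoms: none
Why: Hayashi–Miyaura asymmetric 1,4-addition: the aryl–rhodium species formed by transmetalation adds to the β-carbon of the enoate on the face selected by (R)-BINAP, the sense that gives (R)-3-arylcyclohexanones from cyclohexenone and corresponds to 4R here, and water releases the lactone from the rhodium enolate.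

Step 2
Reactants: 3 (4R)-4-[3,4-bis(benzyloxy)phenyl]oxan-2-one
Product: 4 methyl (3R)-3-[3,4-bis(benzyloxy)phenyl]-5-hydroxypentanoate
Conditions: MeOH, H2SO4 (cat.), rt; NaHCO3, concentrate below 30 °C
Reagents that add atoms: methanol, CO
Why: Acid-catalysed transesterification (ring-opening methanolysis) of the δ-lactone should be driven to the open hydroxy ester by methanol as solvent, and neutralisation before concentration should keep it from closing again; the stereocentre is not involved.

Step 3
Reactants: 4 methyl (3R)-3-[3,4-bis(benzyloxy)phenyl]-5-hydroxypentanoate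
Product: 5 (3R)-3-[3,4-bis(benzyloxy)phenyl]-5-methoxy-5-oxopentanoic acid
Conditions: TEMPO (0.2 equiv), PhI(OAc)2 (2.2 equiv), MeCN/H2O 1:1, rt
Reagents that add atoms: water, O
Why: TEMPO/PhI(OAc)2 oxidation in aqueous acetonitrile should take the primary alcohol through the aldehyde hydrate to the acid under nearly neutral conditions that the benzyl ethers, the methyl ester and the stereocentre tolerate, which leaves the two carboxyl ends differentiated.

Step 4
Reactants: 6 4-(3,4-dimethoxyphenyl)butanoic acid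
Product: 7 4-(3,4-dimethoxyphenyl)butan-1-ol
Conditions: BH3·SMe2 (1.5 equiv), THF, 0 °C to rt; MeOH quench
Reagents that add atoms: none
Why: Borane reduction of a carboxylic acid through the acyloxyborane is chemoselective and leaves the veratryl ring untouched.

Step 5
Reactants: 7 4-(3,4-dimethoxyphenyl)butan-1-ol
Product: 8 4-(3,4-dimethoxyphenyl)butanal
Conditions: TEMPO (0.1 equiv), PhI(OAc)2 (1.1 equiv), CH2Cl2, rt
Reagents that add atoms: none
Why: Anhydrous TEMPO/PhI(OAc)2 oxidation should stop at the aldehyde because no hydrate can form.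

Step 6
Reactants: 8 4-(3,4-dimethoxyphenyl)butanal
Product: 10 3-[2-(3,4-dimethoxyphenyl)ethyl]-4-(morpholin-4-yl)but-3-en-2-one, via morpholine enamine 9 (not isolated)
Conditions: morpholine (1.05 equiv), 4 Å MS, CH2Cl2, rt; then Et3N (1.2 equiv), AcCl (1.1 equiv), 0 °C to rt
Reagents that add atoms: morpholine, C1COCCN1; acetyl chloride, CC(=O)Cl
Why: Stork enamine acylation: the morpholine enamine is acetylated at its β-carbon, the only α-carbon of the aldehyde, and loss of HCl to Et3N gives the push–pull enaminone, so that the acetyl group and the masked formyl carbon sit on the carbon that bears the C6 arm without a regiochemical choice.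

Step 7
Reactants: 5 (3R)-3-[3,4-bis(benzyloxy)phenyl]-5-methoxy-5-oxopentanoic acid; 10 3-[2-(3,4-dimethoxyphenyl)ethyl]-4-(morpholin-4-yl)but-3-en-2-one
Product: 13 methyl (3R)-3-[3,4-bis(benzyloxy)phenyl]-4-{5-[2-(3,4-dimethoxyphenyl)ethyl]-4-oxo-4H-pyran-2-yl}butanoate, via acid chloride 11 (not isolated), via enaminone diketone 12 (not isolated)
Conditions: (COCl)2, DMF (cat.), CH2Cl2, 0 °C; then lithium enolate of 10 (2.2 equiv, from LiN(iPr)2, THF, −78 °C), −78 to −30 °C; then 2 M HCl, rt
Reagents that add atoms: none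
Why: Koreeda-type 4-pyranone synthesis: the α′-lithium enolate of the β-amino enone is C-acylated by the acid chloride much faster than by the methyl ester, and in acid the enol oxygen of the new 1,3-diketone adds to the protonated enaminone carbon and morpholine is expelled; the stereocentre is not touched.

Step 8
Reactants: 13 methyl (3R)-3-[3,4-bis(benzyloxy)phenyl]-4-{5-[2-(3,4-dimethoxyphenyl)ethyl]-4-oxo-4H-pyran-2-yl}butanoate
Product: 16 (3R)-3-[3,4-bis(benzyloxy)phenyl]-3-{2,4-dihydroxy-5-[2-(3,4-dimethoxyphenyl)ethyl]phenyl}propanoic acid, via pyranone acid 14 (not isolated), via diketo aldehyde 15 (not isolated)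
Conditions: degassed 2 M aq. KOH/1,4-dioxane 1:1, Ar, rt then 70 °C; HCl to pH 3 at 0 °C
Reagents that add atoms: potassium hydroxide, [K+].[OH-]
Why: Proposed new method: after saponification of the ester, hydroxide adds to the unsubstituted ring carbon of the pyranone (the future C5; addition at the substituted carbon leads to the same chain) and the ring opens to the enolate of diketo aldehyde 15, whose C4a methylene, as the terminal enolate carbon of the C8a ketone, adds to the C5 aldehyde carbon, after which loss of water and enolisation of the C7 and C8a ketones give the resorcinol irreversibly. The closest known reaction type is the alkali-induced conversion of 2,6-dialkyl-4-pyranones through their 1,3,5-triketones into resorcinols (2,6-dimethyl-4-pyranone to orcinol), in which the acceptor is a ketone, whereas an aldehyde acceptor released from a 6-unsubstituted pyranone has not been shown. The benzene ring closes by a 6-(enolexo)-exo-trig aldol that forms C4a–C5. No stereocentre is formed, and the existing one at C4 is β to both carbonyl groups and bears no leaving group, so it should keep its configuration. The step needs the carbon–carbon closure to outrun reclosure to the pyranone and hydroxide attack at the formyl carbon (retro-Claisen loss of formate). This should be helped because in base the formyl group is held as the enolate of a β-keto aldehyde, because C4a–C5 is the only carbon–carbon closure to a six-membered ring once the ester is a carboxylate, and because aromatisation drains the equilibria.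

Step 9
Reactants: 16 (3R)-3-[3,4-bis(benzyloxy)phenyl]-3-{2,4-dihydroxy-5-[2-(3,4-dimethoxyphenyl)ethyl]phenyl}propanoic acid
Product: 17 (4R)-4-[3,4-bis(benzyloxy)phenyl]-6-[2-(3,4-dimethoxyphenyl)ethyl]-7-hydroxy-3,4-dihydro-2H-chromen-2-one
Conditions: TsOH·H2O (cat.), toluene, 80 °C, 4 Å MS
Reagents that add atoms: none
Why: Acid-catalysed lactonisation (intramolecular esterification) should take place only with the hydroxyl group at C8a, ortho to the benzylic carbon, as a six-membered ring, while the C7 hydroxyl cannot reach the carboxyl group.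

Step 10
Reactants: 17 (4R)-4-[3,4-bis(benzyloxy)phenyl]-6-[2-(3,4-dimethoxyphenyl)ethyl]-7-hydroxy-3,4-dihydro-2H-chromen-2-one
Product: 18 (4R)-4-(3,4-dihydroxyphenyl)-6-[2-(3,4-dimethoxyphenyl)ethyl]-7-hydroxy-3,4-dihydro-2H-chromen-2-one
Conditions: H2 (1 atm), Pd/C (10 %), EtOAc/THF, rt
Reagents that add atoms: none
Why: Catalytic hydrogenolysis cleaves the two benzyl aryl ethers, while the aryl lactone, the methyl ethers and the benzylic C4–H stereocentre are inert under these neutral conditions.

**Compound list**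

1 | 3,4-bis(benzyloxy)phenylboronic acid | OB(O)c1ccc(OCc2ccccc2)c(OCc2ccccc2)c1 | starting material
2 | 5,6-dihydro-2H-pyran-2-one | O=C1C=CCCO1 | starting material
3 | (4R)-4-[3,4-bis(benzyloxy)phenyl]oxan-2-one | O=C1C[C@H](c2ccc(OCc3ccccc3)c(OCc3ccccc3)c2)CCO1 | intermediate
4 | methyl (3R)-3-[3,4-bis(benzyloxy)phenyl]-5-hydroxypentanoate | COC(=O)C[C@H](c1ccc(OCc2ccccc2)c(OCc2ccccc2)c1)CCO | intermediate
5 | (3R)-3-[3,4-bis(benzyloxy)phenyl]-5-methoxy-5-oxopentanoic acid | COC(=O)C[C@H](c1ccc(OCc2ccccc2)c(OCc2ccccc2)c1)CC(=O)O | intermediate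
6 | 4-(3,4-dimethoxyphenyl)butanoic acid | COc1ccc(CCCC(=O)O)cc1OC | starting material
7 | 4-(3,4-dimethoxyphenyl)butan-1-ol | COc1ccc(CCCCO)cc1OC | intermediate
8 | 4-(3,4-dimethoxyphenyl)butanal | COc1ccc(CCCC=O)cc1OC | intermediate
9 | 4-[(1E)-4-(3,4-dimethoxyphenyl)but-1-en-1-yl]morpholine | COc1ccc(CC/C=C/N2CCOCC2)cc1OC | intermediate (not isolated)
10 | (3E)-3-[2-(3,4-dimethoxyphenyl)ethyl]-4-(morpholin-4-yl)but-3-en-2-one | CC(=O)/C(CCc1ccc(OC)c(OC)c1)=C/N1CCOCC1 | intermediate
11 | methyl (3S)-3-[3,4-bis(benzyloxy)phenyl]-5-chloro-5-oxopentanoate (same spatial arrangement as 5; the descriptor changes by ranking only) | COC(=O)C[C@H](c1ccc(OCc2ccccc2)c(OCc2ccccc2)c1)CC(Cl)=O | intermediate (not isolated)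
12 | methyl (3R,8E)-3-[3,4-bis(benzyloxy)phenyl]-8-[2-(3,4-dimethoxyphenyl)ethyl]-9-(morpholin-4-yl)-5,7-dioxonon-8-enoate | COC(=O)C[C@H](c1ccc(OCc2ccccc2)c(OCc2ccccc2)c1)CC(=O)CC(=O)/C(CCc1ccc(OC)c(OC)c1)=C/N1CCOCC1 | intermediate (not isolated)
13 | methyl (3R)-3-[3,4-bis(benzyloxy)phenyl]-4-{5-[2-(3,4-dimethoxyphenyl)ethyl]-4-oxo-4H-pyran-2-yl}butanoate | COC(=O)C[C@H](c1ccc(OCc2ccccc2)c(OCc2ccccc2)c1)Cc1cc(=O)c(CCc2ccc(OC)c(OC)c2)co1 | intermediate
14 | (3R)-3-[3,4-bis(benzyloxy)phenyl]-4-{5-[2-(3,4-dimethoxyphenyl)ethyl]-4-oxo-4H-pyran-2-yl}butanoic acid (present as potassium salt) | OC(=O)C[C@H](c1ccc(OCc2ccccc2)c(OCc2ccccc2)c1)Cc1cc(=O)c(CCc2ccc(OC)c(OC)c2)co1 | intermediate (not isolated)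
15 | (3R)-3-[3,4-bis(benzyloxy)phenyl]-10-(3,4-dimethoxyphenyl)-8-formyl-5,7-dioxodecanoic acid (keto form drawn; present as enolates, C8 of the chain undefined) | OC(=O)C[C@H](c1ccc(OCc2ccccc2)c(OCc2ccccc2)c1)CC(=O)CC(=O)C(C=O)CCc1ccc(OC)c(OC)c1 | intermediate (not isolated)
16 | (3R)-3-[3,4-bis(benzyloxy)phenyl]-3-{2,4-dihydroxy-5-[2-(3,4-dimethoxyphenyl)ethyl]phenyl}propanoic acid | OC(=O)C[C@H](c1ccc(OCc2ccccc2)c(OCc2ccccc2)c1)c1cc(CCc2ccc(OC)c(OC)c2)c(O)cc1O | intermediate
17 | (4R)-4-[3,4-bis(benzyloxy)phenyl]-6-[2-(3,4-dimethoxyphenyl)ethyl]-7-hydroxy-3,4-dihydro-2H-chromen-2-one | COc1ccc(CCc2cc3c(cc2O)OC(=O)C[C@@H]3c2ccc(OCc4ccccc4)c(OCc4ccccc4)c2)cc1OC | intermediate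
18 | (4R)-4-(3,4-dihydroxyphenyl)-6-[2-(3,4-dimethoxyphenyl)ethyl]-7-hydroxy-3,4-dihydro-2H-chromen-2-one | COc1ccc(CCc2cc3c(cc2O)OC(=O)C[C@@H]3c2ccc(O)c(O)c2)cc1OC | target

**Step count**

Total: 10 steps. Longest linear sequence: 7 steps (1, 2, 3, 7, 8, 9, 10); the branch 4, 5, 6 joins at step 7 and is equally long.

**Steps most likely to fail**

Step 8 (Proposed new method). Hydroxide attack at the formyl carbon of the opened chain, with loss of formate, or plain reclosure to the pyranone, may outrun the carbon–carbon closure. The fallback uses known chemistry, sets out from boronic acid 1 and comes back to the route at target 18.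
- 4-Bromoresorcinol is condensed with malic acid in concentrated H2SO4 (von Pechmann) to 6-bromo-7-hydroxy-2H-chromen-2-one F1.
- Benzylation (BnBr, K2CO3, DMF) gives 7-(benzyloxy)-6-bromo-2H-chromen-2-one F2.
- B-alkyl Suzuki–Miyaura coupling of F2 with the 9-BBN adduct of 3,4-dimethoxystyrene (PdCl2(dppf), aq. K3PO4, DMF/THF) gives 7-(benzyloxy)-6-[2-(3,4-dimethoxyphenyl)ethyl]-2H-chromen-2-one F3.
- Asymmetric 1,4-addition of 1 to F3 (Rh(acac)(C2H4)2, (R)-SEGPHOS, dioxane/H2O), the ligand sense known to give (R)-4-arylchroman-2-ones, should give (4R)-7-(benzyloxy)-4-[3,4-bis(benzyloxy)phenyl]-6-[2-(3,4-dimethoxyphenyl)ethyl]-3,4-dihydro-2H-chromen-2-one F4.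
- Hydrogenolysis of F4 (H2, Pd/C) gives 18.

Step 7. Proton transfer from the α-methylene of the acid chloride to the enolate, O-acylation of the enolate, or exchange of the two carboxyl ends of the half-ester chloride through a cyclic acyloxonium ion (loss of enantiomeric purity) may spoil the union. The fallback replaces the acylation by an aldol addition and an oxidation; it sets out from hydroxy ester 4 and comes back at enaminone diketone 12.
- Anhydrous TEMPO/PhI(OAc)2 oxidation of 4 in CH2Cl2 gives methyl (3R)-3-[3,4-bis(benzyloxy)phenyl]-5-oxopentanoate F5.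
- Addition of the lithium enolate of 10 (LiN(iPr)2, THF, −78 °C) to F5 gives methyl (3R)-3-[3,4-bis(benzyloxy)phenyl]-8-[2-(3,4-dimethoxyphenyl)ethyl]-5-hydroxy-9-(morpholin-4-yl)-7-oxonon-8-enoate F6 as a mixture of C5 epimers.
- Dess–Martin oxidation of F6 gives 12, which closes to 13 in acid as in step 7.

Step 6. N-acylation of residual morpholine, self-condensation of the aldehyde enamine or ketene cycloaddition that does not end in the C-acyl enamine may divert the acetylation. The fallback uses a preformed aza-enolate and an acyl donor that cannot form ketene; it sets out from aldehyde 8 and comes back at enaminone 10.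
- Condensation of 8 with cyclohexylamine (MgSO4, CH2Cl2) gives N-cyclohexyl-4-(3,4-dimethoxyphenyl)butan-1-imine F7.
- Deprotonation of F7 (LiN(iPr)2, 2 equiv, THF, −78 to 0 °C) and C-acetylation of the aza-enolate with N-methoxy-N-methylacetamide give (3Z)-4-(cyclohexylamino)-3-[2-(3,4-dimethoxyphenyl)ethyl]but-3-en-2-one F8.
- Amine exchange of F8 with excess morpholine (AcOH cat., toluene, 80 °C) gives 10.

**Further compounds**

F1 | step 8 | 6-bromo-7-hydroxy-2H-chromen-2-one | O=c1ccc2cc(Br)c(O)cc2o1
F2 | step 8 | 7-(benzyloxy)-6-bromo-2H-chromen-2-one | O=c1ccc2cc(Br)c(OCc3ccccc3)cc2o1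
F3 | step 8 | 7-(benzyloxy)-6-[2-(3,4-dimethoxyphenyl)ethyl]-2H-chromen-2-one | COc1ccc(CCc2cc3ccc(=O)oc3cc2OCc2ccccc2)cc1OC
F4 | step 8 | (4R)-7-(benzyloxy)-4-[3,4-bis(benzyloxy)phenyl]-6-[2-(3,4-dimethoxyphenyl)ethyl]-3,4-dihydro-2H-chromen-2-one | COc1ccc(CCc2cc3c(cc2OCc2ccccc2)OC(=O)C[C@@H]3c2ccc(OCc4ccccc4)c(OCc4ccccc4)c2)cc1OC
F5 | step 7 | methyl (3R)-3-[3,4-bis(benzyloxy)phenyl]-5-oxopentanoate | COC(=O)C[C@H](c1ccc(OCc2ccccc2)c(OCc2ccccc2)c1)CC=O
F6 | step 7 | methyl (3R)-3-[3,4-bis(benzyloxy)phenyl]-8-[2-(3,4-dimethoxyphenyl)ethyl]-5-hydroxy-9-(morpholin-4-yl)-7-oxonon-8-enoate (C5 epimers) | COC(=O)C[C@H](c1ccc(OCc2ccccc2)c(OCc2ccccc2)c1)CC(O)CC(=O)/C(CCc1ccc(OC)c(OC)c1)=C/N1CCOCC1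
F7 | step 6 | (E)-N-cyclohexyl-4-(3,4-dimethoxyphenyl)butan-1-imine | COc1ccc(CCC/C=N/C2CCCCC2)cc1OC
F8 | step 6 | (3Z)-4-(cyclohexylamino)-3-[2-(3,4-dimethoxyphenyl)ethyl]but-3-en-2-one | CC(=O)/C(CCc1ccc(OC)c(OC)c1)=C\NC1CCCCC1
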